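The γ-lactone (O–C12–C11–C7–C8) fused to the ten-membered ring is a double retron once C6 is a ketone (germacrane numbering: ring C1–C10, lactone C11–C13). The lactone oxygen on C8 then sits β to the C6 carbonyl (oxa-Michael), and the hydroxylated C11 sits β to it as well (aldol). One operation, a carboxylate oxa-Michael/aldol annulation of pyruvic acid onto a cis,cis-diepoxy cyclodec-7-en-6-one, therefore joins C11–C13 with both oxygens to C7/C8 and closes the lactone. The enone comes from nerol: two Sharpless epoxidations with opposite tartrates set the cis-epoxides, and ring-closing metathesis forms C7=C8. Chelation-controlled reduction at C6 and double angeloylation finish.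

Key step: step 13

Remark: C14 is the methyl on C10 and C15 the methyl on C4; read literally, the target has both epoxides cis-fused to the ring (C2 cis to C9, C3 cis to C6), and that stereoisomer is the one made.

Step 1
Reactants: 1 ethyl (triphenyl-λ5-phosphanylidene)acetate
Product: 3 ethyl 2-(triphenyl-λ5-phosphanylidene)pent-4-enoate, via allylated phosphonium bromide 2 (not isolated)
Conditions: allyl bromide, EtOAc, reflux; then aq NaOH, CH2Cl2, 0 °C
Reagents that add atoms: allyl bromide, C=CCBr
Why: C-alkylation of a stabilised phosphorus ylide by an allylic bromide, followed by deprotonation of the phosphonium salt, should give the α-allylated stabilised ylide; no stereocentre is formed.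

Step 2
Reactants: 4 nerol
Product: 5 (2S,3R)-2,3-epoxynerol
Conditions: Ti(OiPr)4, L-(+)-diethyl tartrate, tBuOOH, 4 Å molecular sieves, CH2Cl2, −20 °C
Reagents that add atoms: tert-butyl hydroperoxide, CC(C)(C)OO
Why: Sharpless asymmetric epoxidation: oxygen goes only to the allylic alcohol alkene, and L-(+)-tartrate should give the (2S,3R)-epoxide, so the reagent sets C4 (R) and C5 (S) and the Z-alkene of nerol becomes the cis-fused 4,5-epoxide.

Step 3
Reactants: 5 (2S,3R)-2,3-epoxynerol
Product: 7 3-[(2R,3S)-3-(hydroxymethyl)-2-methyloxiran-2-yl]propanal, via secondary ozonide 6 (not isolated)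
Conditions: O3, CH2Cl2, −78 °C; then Me2S, −78 → 23 °C
Reagents that add atoms: ozone, [O-][O+]=O
Why: Ozonolysis with reductive work-up cleaves the only remaining alkene to the C1 aldehyde; the epoxide and its stereocentres are not touched.

Step 4
Reactants: 7 3-[(2R,3S)-3-(hydroxymethyl)-2-methyloxiran-2-yl]propanal; 3 ethyl 2-(triphenyl-λ5-phosphanylidene)pent-4-enoate
Product: 8 ethyl (2E)-5-[(2R,3S)-3-(hydroxymethyl)-2-methyloxiran-2-yl]-2-(prop-2-en-1-yl)pent-2-enoate
Conditions: toluene, 80 °C
Reagents that add atoms: none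
Why: Wittig olefination with a stabilised α-substituted ylide should give the E-enoate (ester trans to C2), which places the allyl group (C9) cis to C2 as the cis-fused 1,10-epoxide later requires.

Step 5
Reactants: 8 ethyl (2E)-5-[(2R,3S)-3-(hydroxymethyl)-2-methyloxiran-2-yl]-2-(prop-2-en-1-yl)pent-2-enoate
Product: 9 ethyl (2E)-5-[(2R,3R)-3-formyl-2-methyloxiran-2-yl]-2-(prop-2-en-1-yl)pent-2-enoate
Conditions: Dess–Martin periodinane, pyridine, CH2Cl2, 0 → 23 °C
Reagents that add atoms: none
Why: Dess–Martin oxidation of the primary epoxy alcohol to the epoxy aldehyde under buffered conditions should leave the epoxide, the enoate and the C5 configuration intact.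

Step 6
Reactants: 9 ethyl (2E)-5-[(2R,3R)-3-formyl-2-methyloxiran-2-yl]-2-(prop-2-en-1-yl)pent-2-enoate
Product: 10 ethyl (2E)-5-[(2R,3S)-3-(1-hydroxyprop-2-en-1-yl)-2-methyloxiran-2-yl]-2-(prop-2-en-1-yl)pent-2-enoate (both carbinol epimers)
Conditions: vinylmagnesium bromide, THF, −78 °C; aq NH4Cl
Reagents that add atoms: vinylmagnesium bromide, C=C[Mg]Br
Why: Grignard 1,2-addition is far faster at the aldehyde than at the hindered α-branched enoate at −78 °C; the C6 carbinol forms as an epimer mixture, which does not matter because C6 becomes a ketone in step 11.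

Step 7
Reactants: 10 ethyl (2E)-5-[(2R,3S)-3-(1-hydroxyprop-2-en-1-yl)-2-methyloxiran-2-yl]-2-(prop-2-en-1-yl)pent-2-enoate (both carbinol epimers)
Product: 11 (2E)-5-[(2R,3S)-3-(1-hydroxyprop-2-en-1-yl)-2-methyloxiran-2-yl]-2-(prop-2-en-1-yl)pent-2-en-1-ol (both carbinol epimers)
Conditions: iBu2AlH, CH2Cl2, −78 °C; aq potassium sodium tartrate (KNaC4H4O6)
Reagents that add atoms: none
Why: 1,2-Reduction of the enoate with iBu2AlH gives the allylic alcohol; at −78 °C the epoxide and the isolated alkenes should not react.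

Step 8
Reactants: 11 (2E)-5-[(2R,3S)-3-(1-hydroxyprop-2-en-1-yl)-2-methyloxiran-2-yl]-2-(prop-2-en-1-yl)pent-2-en-1-ol (both carbinol epimers)
Product: 12 1-[(2S,3R)-3-{2-[(2R,3R)-3-(hydroxymethyl)-3-(prop-2-en-1-yl)oxiran-2-yl]ethyl}-3-methyloxiran-2-yl]prop-2-en-1-ol (both carbinol epimers)
Conditions: Ti(OiPr)4, D-(−)-diethyl tartrate, tBuOOH, 4 Å molecular sieves, CH2Cl2, −25 °C
Reagents that add atoms: tert-butyl hydroperoxide, CC(C)(C)OO
Why: Sharpless asymmetric epoxidation: only the primary trisubstituted allylic alcohol should react at a useful rate (the secondary vinyl carbinol is far slower), and D-(−)-tartrate should give the (2R,3R)-epoxide, so the reagent sets C10 and C1 with C9 and C2 cis.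

Step 9
Reactants: 12 1-[(2S,3R)-3-{2-[(2R,3R)-3-(hydroxymethyl)-3-(prop-2-en-1-yl)oxiran-2-yl]ethyl}-3-methyloxiran-2-yl]prop-2-en-1-ol (both carbinol epimers)
Product: 13 [(2R,3R)-3-{2-[(2R,3S)-3-(1-hydroxyprop-2-en-1-yl)-2-methyloxiran-2-yl]ethyl}-2-(prop-2-en-1-yl)oxiran-2-yl]methyl 4-methylbenzenesulfonate (both carbinol epimers)
Conditions: TsCl, Et3N, Me3N·HCl (cat.), CH2Cl2, 0 °C
Reagents that add atoms: 4-methylbenzenesulfonyl chloride, Cc1ccc(cc1)S(Cl)(=O)=O
Why: Sulfonylation should be selective for the primary hydroxyl over the secondary allylic hydroxyl flanked by the epoxide.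

Step 10
Reactants: 13 [(2R,3R)-3-{2-[(2R,3S)-3-(1-hydroxyprop-2-en-1-yl)-2-methyloxiran-2-yl]ethyl}-2-(prop-2-en-1-yl)oxiran-2-yl]methyl 4-methylbenzenesulfonate (both carbinol epimers)
Product: 14 1-[(2S,3R)-3-methyl-3-{2-[(2R,3S)-3-methyl-3-(prop-2-en-1-yl)oxiran-2-yl]ethyl}oxiran-2-yl]prop-2-en-1-ol (both carbinol epimers)
Conditions: NaBH4, DMSO, 60 °C
Reagents that add atoms: none
Why: SN2 displacement of the primary sulfonate by hydride in a dipolar aprotic solvent turns C14 into the methyl group; borohydride without a Lewis acid should not open the trisubstituted epoxides, and no stereocentre is involved.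

Step 11
Reactants: 14 1-[(2S,3R)-3-methyl-3-{2-[(2R,3S)-3-methyl-3-(prop-2-en-1-yl)oxiran-2-yl]ethyl}oxiran-2-yl]prop-2-en-1-ol (both carbinol epimers)
Product: 15 1-[(2R,3R)-3-methyl-3-{2-[(2R,3S)-3-methyl-3-(prop-2-en-1-yl)oxiran-2-yl]ethyl}oxiran-2-yl]prop-2-en-1-one
Conditions: Dess–Martin periodinane, pyridine, CH2Cl2, 0 °C
Reagents that add atoms: none
Why: Dess–Martin oxidation of the secondary allylic alcohol converges both C6 epimers on a single vinyl ketone, which is used at once.

Step 12
Reactants: 15 1-[(2R,3R)-3-methyl-3-{2-[(2R,3S)-3-methyl-3-(prop-2-en-1-yl)oxiran-2-yl]ethyl}oxiran-2-yl]prop-2-en-1-one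
Product: 16 (1R,4R,5R,10S,7Z)-1,10:4,5-diepoxy-4,10-dimethylcyclodec-7-en-6-one (germacrane numbering)
Conditions: second-generation Hoveyda–Grubbs catalyst (10 mol%), 1,4-benzoquinone (20 mol%), toluene (0.5 mM), 80 °C
Reagents that add atoms: none
Why: Ring-closing metathesis: the ruthenium alkylidene should load on the allyl terminus and close onto the electron-poor vinyl ketone, the two cis-epoxides bend the chain like cis-alkenes so that the ten-membered ring closes as the Z-enone, and loss of ethylene together with the poor metathesis reactivity of the conjugated product should make closure irreversible.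

Step 13
Reactants: 16 (1R,4R,5R,10S,7Z)-1,10:4,5-diepoxy-4,10-dimethylcyclodec-7-en-6-one; 17 pyruvic acid
Product: 19 (1R,4R,5R,7R,8R,10S,11R)-1,10:4,5-diepoxy-11-hydroxy-6-oxogermacran-12,8-olide, via C8 pyruvate ester 18 (not isolated)
Conditions: pyruvic acid (5 equiv), iPr2NEt (4 equiv), LiCl (1 equiv), MeCN, 23 → 40 °C
Reagents that add atoms: none
Why: Proposed new method: the pyruvate carboxylate adds to C8 of the Z-enone (oxa-Michael, polarity-matched, oxygen to the β-carbon), and the C6 enolate so formed is held three atoms from the activated pyruvate ketone, which it attacks through C7 before it can revert, so that O–C8 and C7–C11 arise in one pass while the weakly acidic buffer never removes the C9 protons whose loss would open the 1,10-epoxide. The closest known reaction types are the sulfa-Michael/aldol [3+2] annulation of enones with mercaptoacetaldehyde and the oxa-Michael/aldol annulation of enones with salicylaldehydes; here a carboxylate is the heteroatom donor and an α-keto acid carbonyl the acceptor. The only ring closed is the γ-lactone, by a 5-(enolexo)-exo-trig aldol, the C8–O bond being made intermolecularly. C8 should be set by approach of the carboxylate on the ring face opposite the C10 methyl (the face of the 1,10-epoxide oxygen); C7 by closure to the trans-fused lactone, which the reversible steps and the enolisable C7–H also favour thermodynamically; and C11 by the lithium-bridged aldol that places the new hydroxyl syn to the C6 carbonyl, hydrogen-bonded in the product with the methyl outward. Regiochemistry is secured by the enone polarity and chemoselectivity by the carboxylate buffer, to which the epoxides are inert; the facial selectivity at C8 is the one selectivity that rests on the substrate conformation alone.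

Step 14
Reactants: 19 (1R,4R,5R,7R,8R,10S,11R)-1,10:4,5-diepoxy-11-hydroxy-6-oxogermacran-12,8-olide
Product: 20 (1R,4R,5S,6S,7R,8R,10S,11R)-1,10:4,5-diepoxy-6,11-dihydroxygermacran-12,8-olide
Conditions: Zn(BH4)2, Et2O, −30 °C
Reagents that add atoms: none
Why: Chelation-controlled zinc borohydride reduction: zinc bridges the C6 carbonyl with the syn C11 hydroxyl (and the C5 epoxide oxygen) and hydride enters from the convex face of the resulting cis-fused chelate, which should give the 6S alcohol, cis to the C7–C11 bond and erythro to the 4,5-epoxide.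

Step 15
Reactants: 20 (1R,4R,5S,6S,7R,8R,10S,11R)-1,10:4,5-diepoxy-6,11-dihydroxygermacran-12,8-olide; 21 angelic anhydride
Product: 22 (1R,4R,5S,6S,7S,8R,10S,11R)-6,11-bis(angeloyloxy)-1,10:4,5-diepoxygermacran-12,8-olide (CNP0219924.2)
Conditions: angelic anhydride (4 equiv), THF, −78 °C; then LiN(SiMe3)2 (2.4 equiv) added slowly, −78 → −40 °C; aq NH4Cl
Reagents that add atoms: none
Why: O-Acylation of the two lithium alkoxides by angelic anhydride without any nucleophilic amine catalyst should keep the Z-geometry of both angelates; the anhydride is present before the base so that each alkoxide is trapped as it forms, and no stereocentre is touched.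

Compound list
1 | ethyl (triphenyl-λ5-phosphanylidene)acetate | CCOC(=O)C=P(c1ccccc1)(c1ccccc1)c1ccccc1 | starting material
2 | (1-ethoxy-1-oxopent-4-en-2-yl)triphenylphosphonium bromide | CCOC(=O)C(CC=C)[P+](c1ccccc1)(c1ccccc1)c1ccccc1.[Br-] | intermediate
3 | ethyl 2-(triphenyl-λ5-phosphanylidene)pent-4-enoate | CCOC(=O)C(CC=C)=P(c1ccccc1)(c1ccccc1)c1ccccc1 | intermediate
4 | nerol, (2Z)-3,7-dimethylocta-2,6-dien-1-ol | CC(C)=CCC/C(C)=C\CO | starting material
5 | (2S,3R)-2,3-epoxynerol, [(2S,3R)-3-methyl-3-(4-methylpent-3-en-1-yl)oxiran-2-yl]methanol | OC[C@@H]1O[C@]1(C)CCC=C(C)C | intermediate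
6 | secondary ozonide of 5, {(2S,3R)-3-[2-(5,5-dimethyl-1,2,4-trioxolan-3-yl)ethyl]-3-methyloxiran-2-yl}methanol | OC[C@@H]1O[C@]1(C)CCC2OOC(C)(C)O2 | intermediate
7 | 3-[(2R,3S)-3-(hydroxymethyl)-2-methyloxiran-2-yl]propanal | OC[C@@H]1O[C@]1(C)CCC=O | intermediate
8 | ethyl (2E)-5-[(2R,3S)-3-(hydroxymethyl)-2-methyloxiran-2-yl]-2-(prop-2-en-1-yl)pent-2-enoate | OC[C@@H]1O[C@]1(C)CC/C=C(\CC=C)C(=O)OCC | intermediate
9 | ethyl (2E)-5-[(2R,3R)-3-formyl-2-methyloxiran-2-yl]-2-(prop-2-en-1-yl)pent-2-enoate | O=C[C@@H]1O[C@]1(C)CC/C=C(\CC=C)C(=O)OCC | intermediate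
10 | ethyl (2E)-5-[(2R,3S)-3-(1-hydroxyprop-2-en-1-yl)-2-methyloxiran-2-yl]-2-(prop-2-en-1-yl)pent-2-enoate (both carbinol epimers) | C=CC(O)[C@@H]1O[C@]1(C)CC/C=C(\CC=C)C(=O)OCC | intermediate
11 | (2E)-5-[(2R,3S)-3-(1-hydroxyprop-2-en-1-yl)-2-methyloxiran-2-yl]-2-(prop-2-en-1-yl)pent-2-en-1-ol (both carbinol epimers) | C=CC(O)[C@@H]1O[C@]1(C)CC/C=C(\CC=C)CO | intermediate
12 | 1-[(2S,3R)-3-{2-[(2R,3R)-3-(hydroxymethyl)-3-(prop-2-en-1-yl)oxiran-2-yl]ethyl}-3-methyloxiran-2-yl]prop-2-en-1-ol (both carbinol epimers) | C=CC(O)[C@@H]1O[C@]1(C)CC[C@H]2O[C@@]2(CO)CC=C | intermediate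
13 | [(2R,3R)-3-{2-[(2R,3S)-3-(1-hydroxyprop-2-en-1-yl)-2-methyloxiran-2-yl]ethyl}-2-(prop-2-en-1-yl)oxiran-2-yl]methyl 4-methylbenzenesulfonate (both carbinol epimers) | C=CC(O)[C@@H]1O[C@]1(C)CC[C@H]2O[C@@]2(COS(=O)(=O)c3ccc(C)cc3)CC=C | intermediate
14 | 1-[(2S,3R)-3-methyl-3-{2-[(2R,3S)-3-methyl-3-(prop-2-en-1-yl)oxiran-2-yl]ethyl}oxiran-2-yl]prop-2-en-1-ol (both carbinol epimers) | C=CC(O)[C@@H]1O[C@]1(C)CC[C@H]2O[C@@]2(C)CC=C | intermediate
15 | 1-[(2R,3R)-3-methyl-3-{2-[(2R,3S)-3-methyl-3-(prop-2-en-1-yl)oxiran-2-yl]ethyl}oxiran-2-yl]prop-2-en-1-one | C=CC(=O)[C@@H]1O[C@]1(C)CC[C@H]2O[C@@]2(C)CC=C | intermediate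
16 | (1R,4R,5R,10S,7Z)-1,10:4,5-diepoxy-4,10-dimethylcyclodec-7-en-6-one (germacrane numbering) | O=C1/C=C\C[C@]2(C)O[C@@H]2CC[C@@]2(C)O[C@@H]12 | intermediate
17 | pyruvic acid | CC(=O)C(=O)O | starting material
18 | (1R,4R,5R,8R,10S)-1,10:4,5-diepoxy-4,10-dimethyl-6-oxocyclodecan-8-yl 2-oxopropanoate | O=C1C[C@@H](C[C@]3(C)O[C@@H]3CC[C@@]3(C)O[C@@H]13)OC(=O)C(C)=O | intermediate
19 | (1R,4R,5R,7R,8R,10S,11R)-1,10:4,5-diepoxy-11-hydroxy-6-oxogermacran-12,8-olide | O=C1[C@@H]2[C@@H](C[C@]3(C)O[C@@H]3CC[C@@]3(C)O[C@@H]13)OC(=O)[C@]2(C)O | intermediate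
20 | (1R,4R,5S,6S,7R,8R,10S,11R)-1,10:4,5-diepoxy-6,11-dihydroxygermacran-12,8-olide | O[C@H]1[C@@H]2[C@@H](C[C@]3(C)O[C@@H]3CC[C@@]3(C)O[C@@H]13)OC(=O)[C@]2(C)O | intermediate
21 | angelic anhydride, (2Z)-2-methylbut-2-enoic anhydride | C/C=C(/C)C(=O)OC(=O)/C(C)=C\C | starting material
22 | (1R,4R,5S,6S,7S,8R,10S,11R)-6,11-bis(angeloyloxy)-1,10:4,5-diepoxygermacran-12,8-olide (CNP0219924.2) | C/C=C(/C)C(=O)O[C@H]1[C@@H]2[C@@H](C[C@]3(C)O[C@@H]3CC[C@@]3(C)O[C@@H]13)OC(=O)[C@]2(C)OC(=O)/C(C)=C\C | target

Total step count: 15. Longest linear sequence: 14 steps (steps 2–15, from nerol 4 to 22); step 1 is a one-step side branch.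

Steps most likely to fail

Step 13. The carboxylate may add too slowly or too reversibly to the hindered β-carbon, so that self-condensation of pyruvate wins, or attack at C8 may show poor facial selectivity relative to the two epoxides. The fallback uses known chemistry and sets out from enone 16. Copper-catalysed conjugate borylation (B2pin2, CuCl, NaOtBu, a Josiphos ligand whose enantiomer is chosen for the matched case, MeOH, THF) should place boron on C8 under catalyst control and give the β-boryl ketone (1R,4R,5R,8R,10S)-1,10:4,5-diepoxy-4,10-dimethyl-8-(4,4,5,5-tetramethyl-1,3,2-dioxaborolan-2-yl)cyclodecan-6-one F1. Oxidation with NaBO3·4H2O (THF/H2O), with retention at C8, gives the β-hydroxy ketone (1R,4R,5R,8R,10S)-1,10:4,5-diepoxy-8-hydroxy-4,10-dimethylcyclodecan-6-one F2. Esterification with pyruvic acid 17 (DCC, cat. DMAP, CH2Cl2, −20 °C) gives the pyruvate ester 18, this time isolated. An intramolecular aldol under soft enolisation (LiCl, iPr2NEt, MeCN) then closes C7–C11 and comes back to the route at 19.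

Step 12. Intermolecular metathesis (oligomerisation) or polymerisation of the vinyl ketone may outrun closure of the ten-membered ring. The fallback sets out from dienol 14 and closes the ring before the oxidation. Ring-closing metathesis of the free allylic alcohol (second-generation Grubbs catalyst, CH2Cl2, reflux, high dilution), where both termini are electron-neutral and the hydroxyl assists loading, should give the cyclic allylic alcohol (1R,4R,5S,10S,7Z)-1,10:4,5-diepoxy-4,10-dimethylcyclodec-7-en-6-ol F3 (both C6 epimers). Dess–Martin oxidation (pyridine, CH2Cl2) then comes back to the route at enone 16.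

Step 15. The C6 alkoxide may transfer onto the lactone carbonyl (translactonisation to the 6,12-olide) before it is acylated, the hindered tertiary C11 hydroxyl may acylate incompletely, or the angelate may isomerise to the tiglate. The fallback sets out from diol 20 and separates the two acylations. The secondary C6 hydroxyl is acylated first without any alkoxide, by the mixed anhydride made from angelic acid and 2,4,6-trichlorobenzoyl chloride (Et3N, toluene, 80 °C), to give the mono-ester (1R,4R,5S,6S,7S,8R,10S,11R)-6-angeloyloxy-1,10:4,5-diepoxy-11-hydroxygermacran-12,8-olide F4. With C6 blocked, the tertiary C11 hydroxyl is deprotonated with LiN(SiMe3)2 (THF, −78 °C) and acylated with angelic anhydride 21, which comes back to the route at 22.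

Further compounds
F1 | step 13 | (1R,4R,5R,8R,10S)-1,10:4,5-diepoxy-4,10-dimethyl-8-(4,4,5,5-tetramethyl-1,3,2-dioxaborolan-2-yl)cyclodecan-6-one | O=C1C[C@@H](C[C@]3(C)O[C@@H]3CC[C@@]3(C)O[C@@H]13)B4OC(C)(C)C(C)(C)O4
F2 | step 13 | (1R,4R,5R,8R,10S)-1,10:4,5-diepoxy-8-hydroxy-4,10-dimethylcyclodecan-6-one | O=C1C[C@@H](C[C@]3(C)O[C@@H]3CC[C@@]3(C)O[C@@H]13)O
F3 | step 12 | (1R,4R,5S,10S,7Z)-1,10:4,5-diepoxy-4,10-dimethylcyclodec-7-en-6-ol (both C6 epimers) | OC1/C=C\C[C@]2(C)O[C@@H]2CC[C@@]2(C)O[C@@H]12
F4 | step 15 | (1R,4R,5S,6S,7S,8R,10S,11R)-6-angeloyloxy-1,10:4,5-diepoxy-11-hydroxygermacran-12,8-olide | C/C=C(/C)C(=O)O[C@H]1[C@@H]2[C@@H](C[C@]3(C)O[C@@H]3CC[C@@]3(C)O[C@@H]13)OC(=O)[C@]2(C)O
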